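**Assumption:** The target has no stereocentre and no stable stereoaxis (the diaryl ethers rotate freely), so there is no enantiomer to select. It is delivered as the free hydrogen sulfate, as drawn.

## Retrosynthetic overview
1. Cut the S–O bond: the aryl hydrogen sulfate comes from the free phenol (bromoiesol A) and SO3·pyridine.
2. Cut the ring-A C–OH bond: the phenol comes from the corresponding benzaldehyde by Baeyer–Villiger oxidation. The same CHO group serves earlier as the SNAr activator.
3. Cut both diaryl ether C–O bonds in one pot. Ring B is 3,4,5-tribromocatechol and supplies both oxygens. Ring A is 3,5-dibromo-2-fluorobenzaldehyde. Ring C is a 2,4-dibromophenyl(trimethoxyphenyl)iodonium salt.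
4. Tribromocatechol comes from catechol and 3 Br2. The iodonium salt comes from 2,4-dibromo-1-iodobenzene and 1,3,5-trimethoxybenzene.
5. No ring is built, since all three benzene rings are bought. They are joined B–O–A first, then B–O–C.

## Route

**Step 1**
Reactants: 1 catechol
Product: 2 3,4,5-tribromocatechol (3,4,5-tribromobenzene-1,2-diol)
Conditions: Br2 (3.0 equiv), AcOH/CHCl3, 0 °C → rt, 16 h; recrystallise
Reagents that add atoms: bromine, BrBr
Why: Electrophilic aromatic bromination puts the first two bromines para to the OH groups (C4, C5) and the third on one of the two equivalent ortho sites, so only one tribromide can form, and the fourth bromination of the deactivated ring is slow.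

**Step 2**
Reactants: 3 2,4-dibromo-1-iodobenzene; 4 1,3,5-trimethoxybenzene
Product: 6 (2,4-dibromophenyl)(2,4,6-trimethoxyphenyl)iodonium tosylate, via 2,4-dibromo-1-[hydroxy(tosyloxy)-λ3-iodanyl]benzene 5 (not isolated)
Conditions: mCPBA (1.05 equiv), TsOH·H2O (1.05 equiv), MeCN, 77 °C, 30 min; then 4 (1.0 equiv), 77 °C, 10 min; precipitate with Et2O
Reagents that add atoms: p-toluenesulfonic acid (used as monohydrate), Cc1ccc(cc1)S(=O)(=O)O; mCPBA, O=C(OO)c1cccc(Cl)c1 (its oxygen stands only in 5 and leaves as water)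
Why: This is the standard one-pot aryl(TMP)iodonium tosylate synthesis, in which the aryl iodide is oxidised to a Koser-type I(III) species that undergoes SEAr with the very electron-rich arene.

**Step 3**
Reactants: 2 3,4,5-tribromocatechol; 7 3,5-dibromo-2-fluorobenzaldehyde; 6 (2,4-dibromophenyl)(2,4,6-trimethoxyphenyl)iodonium tosylate
Product: 9 3,5-dibromo-2-[3,4,5-tribromo-2-(2,4-dibromophenoxy)phenoxy]benzaldehyde, via 3,5-dibromo-2-(3,4,5-tribromo-2-hydroxyphenoxy)benzaldehyde 8 (not isolated)
Conditions: 2 + 7 (1:1), K2CO3 (3 equiv), dry degassed DMF, Ar, 90 °C, 16 h; cool to 25 °C, add 6 (1.2 equiv), 45 °C, 12 h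
Reagents that add atoms: none
Why: Proposed new method: a site-programmed, one-pot hetero-diarylation of an unsymmetrical polybromocatechol; in stage 1 the C–F of 7 (activated by ortho-CHO and ortho/para-Br) undergoes SNAr, and the less hindered, more basic oxygen next to C6–H attacks faster than the oxygen next to C3–Br; any wrong O-aryl isomer is corrected by a reversible O→O Smiles rearrangement through the spiro-Meisenheimer 1,3-benzodioxole, because 8 holds the better stabilised phenoxide (ortho-Br, about 0.6 pKa unit) and a tri-ortho rather than tetra-ortho-substituted ether; in stage 2 the potassium phenoxide of 8, already present in the flask, exchanges onto I(III) of 6 and ligand-couples at the ipso carbon of the electron-poor, ortho-substituted 2,4-dibromophenyl group, with TMP as the non-transferred dummy aryl; no metal is used, so all seven C–Br bonds survive; even if the Smiles equilibrium stays open in stage 2, the estimated 3–4 kcal/mol bias towards 8 outweighs the higher reactivity of the minor phenoxide; the closest known reaction types are SNAr of catechols on activated fluoroarenes, the Smiles rearrangement of 2-aryloxyphenoxides, and metal-free O-arylation of bromophenols with diaryliodonium salts.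

**Step 4**
Reactants: 9 3,5-dibromo-2-[3,4,5-tribromo-2-(2,4-dibromophenoxy)phenoxy]benzaldehyde
Product: 11 3,5-dibromo-2-[3,4,5-tribromo-2-(2,4-dibromophenoxy)phenoxy]phenol (bromoiesol A), via 3,5-dibromo-2-[3,4,5-tribromo-2-(2,4-dibromophenoxy)phenoxy]phenyl formate 10 (not isolated)
Conditions: mCPBA (3 equiv), CH2Cl2, 40 °C, 24 h; aq Na2S2O3/NaHCO3 wash; crude 10, cat. K2CO3, MeOH, rt, 1 h
Reagents that add atoms: mCPBA, O=C(OO)c1cccc(Cl)c1
Why: In this Baeyer–Villiger (Dakin-type) oxidation the ortho-aryloxy oxygen favours aryl over hydride migration in the Criegee adduct, and the electron-poor aryl formate is cleaved at once by methanolysis.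

**Step 5**
Reactants: 11 bromoiesol A
Product: 12 bromoiesol A sulfate (3,5-dibromo-2-[3,4,5-tribromo-2-(2,4-dibromophenoxy)phenoxy]phenyl hydrogen sulfate)
Conditions: SO3·pyridine (4 equiv), pyridine, 40 °C, 6 h; then Dowex 50W-X8 (H+ form), MeOH, 0 °C; lyophilise and store cold
Reagents that add atoms: sulfur trioxide–pyridine complex, O=S(=O)([O-])[n+]1ccccc1
Why: O-sulfation of the only free and unhindered phenol with an SO3–amine complex gives the pyridinium sulfate, and cold cation exchange then gives the protonated form.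

## Compound list
1 | catechol | Oc1ccccc1O | starting material
2 | 3,4,5-tribromocatechol | Oc1cc(Br)c(Br)c(Br)c1O | intermediate
3 | 2,4-dibromo-1-iodobenzene | Brc1ccc(I)c(Br)c1 | starting material
4 | 1,3,5-trimethoxybenzene | COc1cc(OC)cc(OC)c1 | starting material
5 | 2,4-dibromo-1-[hydroxy(tosyloxy)-λ3-iodanyl]benzene | Cc1ccc(cc1)S(=O)(=O)OI(O)c1ccc(Br)cc1Br | intermediate (not isolated)
6 | (2,4-dibromophenyl)(2,4,6-trimethoxyphenyl)iodonium tosylate | COc1cc(OC)c([I+]c2ccc(Br)cc2Br)c(OC)c1.Cc1ccc(cc1)S(=O)(=O)[O-] | intermediate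
7 | 3,5-dibromo-2-fluorobenzaldehyde | O=Cc1cc(Br)cc(Br)c1F | starting material
8 | 3,5-dibromo-2-(3,4,5-tribromo-2-hydroxyphenoxy)benzaldehyde | O=Cc1cc(Br)cc(Br)c1Oc1cc(Br)c(Br)c(Br)c1O | intermediate (not isolated)
9 | 3,5-dibromo-2-[3,4,5-tribromo-2-(2,4-dibromophenoxy)phenoxy]benzaldehyde | O=Cc1cc(Br)cc(Br)c1Oc1cc(Br)c(Br)c(Br)c1Oc1ccc(Br)cc1Br | intermediate
10 | 3,5-dibromo-2-[3,4,5-tribromo-2-(2,4-dibromophenoxy)phenoxy]phenyl formate | O=COc1cc(Br)cc(Br)c1Oc1cc(Br)c(Br)c(Br)c1Oc1ccc(Br)cc1Br | intermediate (not isolated)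
11 | bromoiesol A | Oc1cc(Br)cc(Br)c1Oc1cc(Br)c(Br)c(Br)c1Oc1ccc(Br)cc1Br | intermediate
12 | bromoiesol A sulfate | O=S(=O)(O)Oc1cc(Br)cc(Br)c1Oc1cc(Br)c(Br)c(Br)c1Oc1ccc(Br)cc1Br | target

## Step count
- **Total steps:** 5.
- **Longest linear sequence:** 4 (steps 1 → 3 → 4 → 5). The branch 2 → 3 → 4 → 5 is equally long.

## Steps most likely to fail

**Step 3 (proposed new step).**
- The risks are incomplete selectivity between the two catechol oxygens and closure of 8 to a dibenzodioxin through the ortho C–Br of ring A.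
- A further risk is leakage through the minor Smiles isomer, or sluggish arylation of the hindered, weakly nucleophilic phenoxide, in the second stage.
- The fallback uses known chemistry. It sets out from 6 and 7, with commercial guaiacol as an extra starting material, and comes back at 9.
- Guaiacol is tribrominated (Br2, 3 equiv, AcOH) to 2,3,4-tribromo-6-methoxyphenol F1. Its only free OH is the one next to bromine, so the two oxygens are told apart by the methyl group rather than by selectivity.
- F1 is O-arylated with 6 (K2CO3, MeCN, 50 °C) to 1,2,3-tribromo-4-(2,4-dibromophenoxy)-5-methoxybenzene F2.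
- BBr3 (CH2Cl2, −78 °C → rt) then frees 3,4,5-tribromo-2-(2,4-dibromophenoxy)phenol F3.
- An ordinary SNAr of this single phenol on 7 (K2CO3, DMF, 90 °C) gives 9. No free ortho-phenoxide is present at that stage, so neither Smiles rearrangement nor dioxin closure can occur.

**Step 4.**
- The risk is that the two bromines meta to the formyl group lower the migratory aptitude of the aryl group. Hydride migration would then give the benzoic acid instead of formate 10.
- The fallback sets out from 9 and comes back at 11. It removes the competing hydride by turning the aldehyde into a methyl ketone.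
- MeMgBr (THF, −78 °C) gives racemic 1-{3,5-dibromo-2-[3,4,5-tribromo-2-(2,4-dibromophenoxy)phenoxy]phenyl}ethanol F4.
- Dess–Martin periodinane gives 1-{3,5-dibromo-2-[3,4,5-tribromo-2-(2,4-dibromophenoxy)phenoxy]phenyl}ethanone F5.
- Trifluoroperacetic acid (urea·H2O2/TFAA, Na2HPO4, CH2Cl2) gives 3,5-dibromo-2-[3,4,5-tribromo-2-(2,4-dibromophenoxy)phenoxy]phenyl acetate F6, because aryl always migrates in preference to methyl.
- Methanolysis (cat. K2CO3, MeOH) gives 11.

**Step 5.**
- The risk is that the free aryl hydrogen sulfate hydrolyses autocatalytically during isolation, or that the polar product cannot be separated from the sulfation salts.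
- The fallback sets out from 11 and comes back at 12. It carries the sulfate as a neutral diester that can be chromatographed.
- 11 reacts with isobutyl chlorosulfate (CC(C)COS(=O)(=O)Cl; NaH, THF, 0 °C) to give isobutyl 3,5-dibromo-2-[3,4,5-tribromo-2-(2,4-dibromophenoxy)phenoxy]phenyl sulfate F7.
- NaI in acetone at 55 °C dealkylates F7 to sodium 3,5-dibromo-2-[3,4,5-tribromo-2-(2,4-dibromophenoxy)phenoxy]phenyl sulfate F8, the bench-stable storage form.
- A short partition between cold 1 M HCl and EtOAc, done just before use, gives 12.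

## Further compounds
F1 | step 3 | 2,3,4-tribromo-6-methoxyphenol | COc1cc(Br)c(Br)c(Br)c1O
F2 | step 3 | 1,2,3-tribromo-4-(2,4-dibromophenoxy)-5-methoxybenzene | COc1cc(Br)c(Br)c(Br)c1Oc1ccc(Br)cc1Br
F3 | step 3 | 3,4,5-tribromo-2-(2,4-dibromophenoxy)phenol | Oc1cc(Br)c(Br)c(Br)c1Oc1ccc(Br)cc1Br
F4 | step 4 | 1-{3,5-dibromo-2-[3,4,5-tribromo-2-(2,4-dibromophenoxy)phenoxy]phenyl}ethanol (racemic) | CC(O)c1cc(Br)cc(Br)c1Oc1cc(Br)c(Br)c(Br)c1Oc1ccc(Br)cc1Br
F5 | step 4 | 1-{3,5-dibromo-2-[3,4,5-tribromo-2-(2,4-dibromophenoxy)phenoxy]phenyl}ethanone | CC(=O)c1cc(Br)cc(Br)c1Oc1cc(Br)c(Br)c(Br)c1Oc1ccc(Br)cc1Br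
F6 | step 4 | 3,5-dibromo-2-[3,4,5-tribromo-2-(2,4-dibromophenoxy)phenoxy]phenyl acetate | CC(=O)Oc1cc(Br)cc(Br)c1Oc1cc(Br)c(Br)c(Br)c1Oc1ccc(Br)cc1Br
F7 | step 5 | isobutyl 3,5-dibromo-2-[3,4,5-tribromo-2-(2,4-dibromophenoxy)phenoxy]phenyl sulfate | CC(C)COS(=O)(=O)Oc1cc(Br)cc(Br)c1Oc1cc(Br)c(Br)c(Br)c1Oc1ccc(Br)cc1Br
F8 | step 5 | sodium 3,5-dibromo-2-[3,4,5-tribromo-2-(2,4-dibromophenoxy)phenoxy]phenyl sulfate | [Na+].[O-]S(=O)(=O)Oc1cc(Br)cc(Br)c1Oc1cc(Br)c(Br)c(Br)c1Oc1ccc(Br)cc1Br
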